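- The target and the uncatalysed product both grow from substrate and dissolved gas, so their rates keep a fixed ratio: the selectivity factor ρ, the catalysed constant times [catalyst] over the uncatalysed constant, here 0.834.

    substrate + dissolved gas → uncatalysed product (k1 = 9.1 M⁻¹ s⁻¹)
    gas phase ⇌ dissolved gas, rate k2*(csat - [dissolved gas]) (k2 = 5.9 s⁻¹, csat = 3.1 mM)
    2 substrate → homo dimer (k3 = 0.97 M⁻¹ s⁻¹)
    substrate + dissolved gas + catalyst → catalyst + target (k4 = 69000 M⁻² s⁻¹)

substrate 41 mM; gas phase 3.1 mM (held); catalyst 0.11 mM; time 15 s

- in percentages every species weighs as the substrate in it: one homo dimer counts as two
- a doubled species enters its step squared and goes two at a time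
- at the start none of the gas is dissolved
- run time (flask): 15 s

- ochre: doubling the transfer coefficient of step 2, all else as stated
- grey: doubling the amount of catalyst, all else as stated
- red: doubling the saturation concentration of gas phase, all else as stated

1. how much target there is at 15 s, in percent of the substrate charged
2. the change that raises the amount of target at 15 s, in percent of the substrate charged most ("none" if none brings more than 2 percentage points) (ochre / grey / red / none)
3. amount of target at 15 s, in percent of the substrate charged, after grey

- For a first ceiling I held substrate at its charge and dissolved gas at saturation, which gave 35.3% target.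
- Substrate falls, though. I integrated its loss by the gas paths and by dimerisation, with the gas still saturated, and the ceiling dropped to 17.9%, with mean [substrate] at 50.7% of the charge.
- For the floor, the gas paths used dissolved gas at 0.684 s⁻¹ at the charge, slower than transfer at 5.9 s⁻¹, so I took 2.78 mM as [dissolved gas] and started the clock 0.169 s late, which gave 16.3%.
- I committed to the middle of that bracket, 17.1%.
- With the gas saturated, red and grey each double the target rate at a given [substrate], but grey doubles ρ and red leaves it alone, while ochre stays under the ceiling. At saturation red gave 28.0% and grey 31.9%, so I chose grey.
- The forecast gave 16.9% (15.5% to 18.5%), inside my bracket, then grey and 29.7% (27.5% to 32%), saying “Doubling the catalyst lifts that share most”.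
- The simulation gave 16.8%, between my bounds, and grey as best: it gained 13 percentage points and reached 29.7%, against 10 points for red and 0.53 points for ochre.
- At 15.0 s this flask's uncatalysed path used dissolved gas 1.2 times as fast as the target path, and the inverse of ρ is 1.20. Target stood at 16.8% beside 20.1% uncatalysed product, a ratio of 0.836.
- In the neighbour flask with 0.44 mM catalyst, ρ becomes 3.34, and that flask held 47.9% target beside 14.4% uncatalysed product, a ratio of 3.33.

All constants are assumed; the flask was simulated.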